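**Retrosynthetic overview**

1. The strategy rests on ring A carbon C6, which carries C3″H(propyl)–C2″H2–C1″O2H beside the enolic O5 on C5: this is a 4-propyl-3,4-dihydrocoumarin (ring C) with its O5–C1″ ester bond hydrolysed.
2. Ring C is cut at O5–C1″ and C2″–C1″, with C1″ coming from carbon monoxide and the C3″–H bond from a palladium hydride; this leads back to a 2-(pent-1-en-2-yl)phenol made from butyrylphloroglucinol.
3. Chromanone ring B is cut at O1–C2 (oxa-Michael addition onto an 8-tigloyl group, cis-2,3-dimethyl by a cinchona base).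
4. At C8, the C8–C1′ bond comes from a Negishi coupling with a limonene-derived (S)-alkyl iodide, and the quaternary centre from a dearomative prenylation.
5. Ring order: ring A is bought (phloroglucinol), ring C closes in step 4, ring B in step 7, ring A is dearomatised in step 15, and ring C is opened in step 16.

Key step: step 4

**Remarks on the chemistry**

- Assumption: the antipode of each chiral controller (DIOP in step 4, the cinchona base in step 7, the Trost ligand in step 15) that gives the drawn configuration is assigned in a first run on the real substrate; both antipodes or pseudo-enantiomers are commercial.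
- Numbering: compounds 13–28 are numbered as pyrano[2,3-f]chromenes. O1/C2/C3/C4 are O5/C1″/C2″/C3″ of the target; C4a = C6, C5 = C7, C6 = C8, C6a = C8a, O7 = O1, C8 = C2, C9 = C3, C10 = C4, C10a = C4a, C10b = C5 of the target.

**Route**

Step 1
Reactants: 1 phloroglucinol; 2 butyryl chloride
Product: 3 1-(2,4,6-trihydroxyphenyl)butan-1-one
Conditions: AlCl3 (3.5 equiv), PhNO2/CH2Cl2, 0 to 50 °C; cold aq. HCl
Reagents that add atoms: none
Why: Friedel–Crafts C-acylation of the strongly activated triol should stop after one acyl group because the chelated aryl ketone deactivates the ring.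

Step 2
Reactants: 3 1-(2,4,6-trihydroxyphenyl)butan-1-one; 4 benzyl bromide
Product: 5 1-[2,4-bis(benzyloxy)-6-hydroxyphenyl]butan-1-one
Conditions: BnBr (2.05 equiv in all), K2CO3 (2.1 equiv), DMF, 0 °C to rt
Reagents that add atoms: benzyl bromide (second equivalent of 4), BrCc1ccccc1
Why: Two successive Williamson etherifications under carbonate base should take the para hydroxyl and one ortho hydroxyl, each with one equivalent of benzyl bromide, while the second ortho hydroxyl stays hydrogen-bonded to the ketone and is the least nucleophilic.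

Step 3
Reactants: 5 1-[2,4-bis(benzyloxy)-6-hydroxyphenyl]butan-1-one; 6 methyltriphenylphosphonium bromide
Product: 7 3,5-bis(benzyloxy)-2-(pent-1-en-2-yl)phenol
Conditions: Ph3PCH3Br (3 equiv), KOtBu (3 equiv), THF, 0 °C, then 5, reflux; aq. NH4Cl
Reagents that add atoms: none
Why: Wittig methylenation with excess ylide (one equivalent is spent on the phenol) should give only the 1,1-disubstituted alkene, avoiding the positional isomers that a Grignard addition followed by dehydration would give.

Step 4
Reactants: 7 3,5-bis(benzyloxy)-2-(pent-1-en-2-yl)phenol; 8 carbon monoxide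
Product: 9 (4S)-5,7-bis(benzyloxy)-4-propyl-3,4-dihydro-2H-chromen-2-one
Conditions: Pd(OAc)2 (5 mol %), (R,R)- or (S,S)-DIOP (10 mol %), CO/H2 (1:1, 35 bar), CH2Cl2, 100 °C
Reagents that add atoms: none
Why: Pd(OAc)2, the bisphosphine and CO/H2 should give a divalent palladium hydride that delivers hydrogen to the benzylic alkene carbon (the future C3″) and palladium to the CH2 terminus, after which CO inserts to make the C2″–C1″ bond and the acyl group is taken up by the neighbouring phenol oxygen (O5–C1″), releasing zerovalent palladium that is reprotonated. The closest known reaction is the palladium-catalysed asymmetric cyclocarbonylation of 2-(1-methylvinyl)phenols to 4-methyl-3,4-dihydrocoumarins. Ring C closes by 6-exo-trig attack of the phenol oxygen on the acylpalladium carbon. The new stereocentre is made in the hydropalladation, where the C2-symmetric bisphosphine on palladium selects the alkene face. The step needs anti-Markovnikov regioselectivity and a single lactonisation: the opposite insertion would put palladium on a tertiary, doubly ortho-substituted benzylic carbon, and only one ortho hydroxyl is free because the other two oxygens are benzylated.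

Step 5
Reactants: 9 (4S)-5,7-bis(benzyloxy)-4-propyl-3,4-dihydro-2H-chromen-2-one
Product: 10 (4S)-5,7-dihydroxy-4-propyl-3,4-dihydro-2H-chromen-2-one
Conditions: H2 (1 atm), 10% Pd/C, EtOAc, rt
Reagents that add atoms: none
Why: Hydrogenolysis of both benzyl ethers is done before any alkene is in the molecule, and the aryl lactone and the C4 stereocentre should be inert.

Step 6
Reactants: 10 (4S)-5,7-dihydroxy-4-propyl-3,4-dihydro-2H-chromen-2-one; 11 tigloyl chloride [(2E)-2-methylbut-2-enoyl chloride]
Product: 12 (4S)-5,7-dihydroxy-8-[(2E)-2-methylbut-2-enoyl]-4-propyl-3,4-dihydro-2H-chromen-2-one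
Conditions: AlCl3 (3 equiv), PhNO2/ClCH2CH2Cl, 0 °C to rt; cold aq. HCl
Reagents that add atoms: none
Why: Friedel–Crafts acylation should go to C8, which is ortho to 7-OH and para to 5-OH like the 4-position of a resorcinol, in preference to C6 between the two hydroxyls, as is known for 5,7-dihydroxy-4-propylcoumarin.

Step 7
Reactants: 12 (4S)-5,7-dihydroxy-8-[(2E)-2-methylbut-2-enoyl]-4-propyl-3,4-dihydro-2H-chromen-2-one
Product: 13 (4S,8R,9S)-5-hydroxy-8,9-dimethyl-4-propyl-3,4,8,9-tetrahydro-2H,10H-pyrano[2,3-f]chromene-2,10-dione (cis-8,9-dimethyl)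
Conditions: (−)-quinine (0.2 equiv; quinidine if the sense is opposite), PhCl, 15 °C
Reagents that add atoms: none
Why: Cinchona-base-catalysed intramolecular oxa-Michael addition of the chelated 7-OH to the tigloyl enone should set the O–CH(CH3) centre under control of the alkaloid, and kinetic protonation of the enol gives the cis-dimethylchromanone.

Step 8
Reactants: 13 (4S,8R,9S)-5-hydroxy-8,9-dimethyl-4-propyl-3,4,8,9-tetrahydro-2H,10H-pyrano[2,3-f]chromene-2,10-dione
Product: 14 (4S,8R,9S)-5-hydroxy-6-iodo-8,9-dimethyl-4-propyl-3,4,8,9-tetrahydro-2H,10H-pyrano[2,3-f]chromene-2,10-dione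
Conditions: NIS (1.05 equiv), CH2Cl2, 0 °C, dark
Reagents that add atoms: N-iodosuccinimide, O=C1CCC(=O)N1I
Why: Electrophilic aromatic iodination should take the only remaining ring C–H, which lies ortho to the free hydroxyl and to the chromanone ether oxygen.

Step 9
Reactants: 15 (+)-limonene 1,2-oxide [(4R)-1-methyl-4-(prop-1-en-2-yl)-7-oxabicyclo[4.1.0]heptane, cis/trans mixture at the epoxide]
Product: 16 (3R)-6-oxo-3-(prop-1-en-2-yl)heptanal
Conditions: HIO4·2H2O (1.2 equiv), THF/H2O, 0 °C to rt
Reagents that add atoms: water, O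
Why: Periodic acid should open the epoxide to the diol and cleave it in the same flask (glycol cleavage), so both epoxide diastereomers converge on one keto aldehyde and the isopropenyl-bearing stereocentre is untouched.

Step 10
Reactants: 16 (3R)-6-oxo-3-(prop-1-en-2-yl)heptanal
Product: 17 (3R)-6-oxo-3-(prop-1-en-2-yl)heptanoic acid
Conditions: NaClO2, NaH2PO4, 2-methylbut-2-ene, t-BuOH/H2O, 0 °C to rt
Reagents that add atoms: sodium chlorite, [Na+].[O-]Cl=O
Why: Pinnick oxidation should convert only the aldehyde, with 2-methylbut-2-ene trapping hypochlorous acid so that the isopropenyl group survives.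

Step 11
Reactants: 17 (3R)-6-oxo-3-(prop-1-en-2-yl)heptanoic acid; 6 methyltriphenylphosphonium bromide
Product: 18 (3R)-6-methyl-3-(prop-1-en-2-yl)hept-6-enoic acid
Conditions: Ph3PCH3Br (2.5 equiv), KOtBu (3.5 equiv), THF, 0 °C to rt; aq. HCl to pH 3
Reagents that add atoms: none
Why: Wittig methylenation of the methyl ketone tolerates the carboxylate, and the stereocentre is β to the carboxyl and cannot enolise.

Step 12
Reactants: 18 (3R)-6-methyl-3-(prop-1-en-2-yl)hept-6-enoic acid
Product: 20 (3S)-3-(iodomethyl)-2,6-dimethylhepta-1,6-diene, via Barton ester 19 (not isolated)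
Conditions: N-hydroxypyridine-2-thione, DCC, CH2Cl2, 0 °C, dark; then CHI3 (3 equiv), tungsten lamp, rt
Reagents that add atoms: iodoform, IC(I)I
Why: Barton decarboxylative iodination should give the primary alkyl radical, which takes iodine from iodoform faster than it can cyclise onto either alkene; the stereocentre is not a radical site and its descriptor changes only because CH2I outranks isopropenyl.

Step 13
Reactants: 14 (4S,8R,9S)-5-hydroxy-6-iodo-8,9-dimethyl-4-propyl-3,4,8,9-tetrahydro-2H,10H-pyrano[2,3-f]chromene-2,10-dione; 20 (3S)-3-(iodomethyl)-2,6-dimethylhepta-1,6-diene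
Product: 24 (4S,8R,9S)-5-hydroxy-8,9-dimethyl-6-[(2R)-5-methyl-2-(prop-1-en-2-yl)hex-5-en-1-yl]-4-propyl-3,4,8,9-tetrahydro-2H,10H-pyrano[2,3-f]chromene-2,10-dione, via alkylzinc iodide 21 (not isolated), via aryl trimethylsilyl ether 22 (not isolated), via coupled trimethylsilyl ether 23 (not isolated)
Conditions: 20, Zn dust (activated with BrCH2CH2Br and Me3SiCl), LiCl, THF, 40 °C; 14, N,O-bis(trimethylsilyl)acetamide, THF, rt; combine, Pd(OAc)2 (5 mol %), SPhos (10 mol %), THF, rt to 35 °C; 1 M aq. citric acid
Reagents that add atoms: none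
Why: Negishi coupling: zinc inserts into the primary C–I bond without touching the β stereocentre, the phenol is masked in the flask as its silyl ether so that it cannot protonate the organozinc, and the biarylphosphine should promote coupling at the hindered di-ortho-oxygenated aryl iodide ahead of β-hydride elimination.

Step 14
Reactants: 25 3-methylbut-2-en-1-ol (prenol); 26 di-tert-butyl dicarbonate
Product: 27 tert-butyl 3-methylbut-2-en-1-yl carbonate
Conditions: Boc2O (1.2 equiv), n-Bu4NHSO4 (cat.), 30% aq. NaOH, CH2Cl2, 0 °C to rt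
Reagents that add atoms: none
Why: Phase-transfer acylation of the primary allylic alcohol with Boc2O is a standard preparation of allylic tert-butyl carbonates.

Step 15
Reactants: 24 (4S,8R,9S)-5-hydroxy-8,9-dimethyl-6-[(2R)-5-methyl-2-(prop-1-en-2-yl)hex-5-en-1-yl]-4-propyl-3,4,8,9-tetrahydro-2H,10H-pyrano[2,3-f]chromene-2,10-dione; 27 tert-butyl 3-methylbut-2-en-1-yl carbonate
Product: 28 (4S,6R,8R,9S)-8,9-dimethyl-6-(3-methylbut-2-en-1-yl)-6-[(2R)-5-methyl-2-(prop-1-en-2-yl)hex-5-en-1-yl]-4-propyl-3,4,8,9-tetrahydro-2H-pyrano[2,3-f]chromene-2,5,10(6H)-trione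
Conditions: Pd2(dba)3·CHCl3 (2.5 mol %), (R,R)- or (S,S)-DACH-phenyl Trost ligand (7.5 mol %), 27 (1.3 equiv), toluene, 0 °C to rt
Reagents that add atoms: none
Why: Proposed new method: zerovalent palladium ionises 27 to a cationic π-prenyl complex of divalent palladium plus tert-butoxide (after loss of CO2), which deprotonates the acidic phenol; the phenoxide then attacks the unsubstituted allyl terminus through C6, the less hindered of its two ortho carbons, with the C6 face chosen by the chiral pocket of the ligand, and any O-prenyl ether re-ionises because the aryloxide is a good leaving group, so the C-alkylated dienone should accumulate without external base; the closest known reactions are the palladium/Trost-ligand asymmetric allylic dearomatisation of 1-substituted 2-naphthols, the palladium-catalysed asymmetric linear prenylation of oxindoles to quaternary centres, and the base-mediated dearomative prenylation of acylphloroglucinols.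

Step 16
Reactants: 28 (4S,6R,8R,9S)-8,9-dimethyl-6-(3-methylbut-2-en-1-yl)-6-[(2R)-5-methyl-2-(prop-1-en-2-yl)hex-5-en-1-yl]-4-propyl-3,4,8,9-tetrahydro-2H-pyrano[2,3-f]chromene-2,5,10(6H)-trione
Product: 29 (3S)-3-{(2R,3S,8R)-5-hydroxy-2,3-dimethyl-8-(3-methylbut-2-en-1-yl)-8-[(2R)-5-methyl-2-(prop-1-en-2-yl)hex-5-en-1-yl]-4,7-dioxo-3,4,7,8-tetrahydro-2H-chromen-6-yl}hexanoic acid (CNP0294320.1)
Conditions: LiOH (3 equiv), THF/H2O (3:1), 0 °C, short; cold 1 M HCl to pH 3
Reagents that add atoms: lithium hydroxide, [Li+].[OH-]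
Why: Saponification of the enol lactone, an activated ester, should be much faster than enolisation at C3, and the resulting dianion (carboxylate plus triketone enolate) should protect the cis-chromanone from epimerisation until acidification.

**Compound list**

1 | phloroglucinol | Oc1cc(O)cc(O)c1 | starting material
2 | butyryl chloride | CCCC(Cl)=O | starting material
3 | 1-(2,4,6-trihydroxyphenyl)butan-1-one | CCCC(=O)c1c(O)cc(O)cc1O | intermediate
4 | benzyl bromide | BrCc1ccccc1 | starting material
5 | 1-[2,4-bis(benzyloxy)-6-hydroxyphenyl]butan-1-one | CCCC(=O)c1c(O)cc(OCc2ccccc2)cc1OCc1ccccc1 | intermediate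
6 | methyltriphenylphosphonium bromide | C[P+](c1ccccc1)(c1ccccc1)c1ccccc1.[Br-] | starting material
7 | 3,5-bis(benzyloxy)-2-(pent-1-en-2-yl)phenol | CCCC(=C)c1c(O)cc(OCc2ccccc2)cc1OCc1ccccc1 | intermediate
8 | carbon monoxide | [C-]#[O+] | starting material
9 | (4S)-5,7-bis(benzyloxy)-4-propyl-3,4-dihydro-2H-chromen-2-one | CCC[C@H]1CC(=O)Oc2cc(OCc3ccccc3)cc(OCc3ccccc3)c12 | intermediate
10 | (4S)-5,7-dihydroxy-4-propyl-3,4-dihydro-2H-chromen-2-one | CCC[C@H]1CC(=O)Oc2cc(O)cc(O)c12 | intermediate
11 | tigloyl chloride, (2E)-2-methylbut-2-enoyl chloride | C/C=C(\C)C(Cl)=O | starting material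
12 | (4S)-5,7-dihydroxy-8-[(2E)-2-methylbut-2-enoyl]-4-propyl-3,4-dihydro-2H-chromen-2-one | CCC[C@H]1CC(=O)Oc2c(C(=O)/C(C)=C/C)c(O)cc(O)c12 | intermediate
13 | (4S,8R,9S)-5-hydroxy-8,9-dimethyl-4-propyl-3,4,8,9-tetrahydro-2H,10H-pyrano[2,3-f]chromene-2,10-dione | CCC[C@H]1CC(=O)Oc2c3C(=O)[C@@H](C)[C@@H](C)Oc3cc(O)c12 | intermediate
14 | (4S,8R,9S)-5-hydroxy-6-iodo-8,9-dimethyl-4-propyl-3,4,8,9-tetrahydro-2H,10H-pyrano[2,3-f]chromene-2,10-dione | CCC[C@H]1CC(=O)Oc2c3C(=O)[C@@H](C)[C@@H](C)Oc3c(I)c(O)c12 | intermediate
15 | (+)-limonene 1,2-oxide, (4R), cis/trans mixture at the epoxide | CC12OC1C[C@@H](CC2)C(=C)C | starting material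
16 | (3R)-6-oxo-3-(prop-1-en-2-yl)heptanal | O=CC[C@@H](CCC(C)=O)C(=C)C | intermediate
17 | (3R)-6-oxo-3-(prop-1-en-2-yl)heptanoic acid | OC(=O)C[C@@H](CCC(C)=O)C(=C)C | intermediate
18 | (3R)-6-methyl-3-(prop-1-en-2-yl)hept-6-enoic acid | OC(=O)C[C@@H](CCC(C)=C)C(=C)C | intermediate
19 | Barton ester of 18 (2-thioxopyridin-1(2H)-yl ester) | O=C(ON1C=CC=CC1=S)C[C@@H](CCC(C)=C)C(=C)C | intermediate
20 | (3S)-3-(iodomethyl)-2,6-dimethylhepta-1,6-diene | IC[C@@H](CCC(C)=C)C(=C)C | intermediate
21 | [(2S)-5-methyl-2-(prop-1-en-2-yl)hex-5-en-1-yl]zinc iodide | I[Zn]C[C@@H](CCC(C)=C)C(=C)C | intermediate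
22 | trimethylsilyl ether of 14 | CCC[C@H]1CC(=O)Oc2c3C(=O)[C@@H](C)[C@@H](C)Oc3c(I)c(O[Si](C)(C)C)c12 | intermediate
23 | trimethylsilyl ether of 24 | CCC[C@H]1CC(=O)Oc2c3C(=O)[C@@H](C)[C@@H](C)Oc3c(C[C@@H](CCC(C)=C)C(=C)C)c(O[Si](C)(C)C)c12 | intermediate
24 | (4S,8R,9S)-5-hydroxy-8,9-dimethyl-6-[(2R)-5-methyl-2-(prop-1-en-2-yl)hex-5-en-1-yl]-4-propyl-3,4,8,9-tetrahydro-2H,10H-pyrano[2,3-f]chromene-2,10-dione | CCC[C@H]1CC(=O)Oc2c3C(=O)[C@@H](C)[C@@H](C)Oc3c(C[C@@H](CCC(C)=C)C(=C)C)c(O)c12 | intermediate
25 | 3-methylbut-2-en-1-ol (prenol) | CC(C)=CCO | starting material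
26 | di-tert-butyl dicarbonate | CC(C)(C)OC(=O)OC(=O)OC(C)(C)C | starting material
27 | tert-butyl 3-methylbut-2-en-1-yl carbonate | CC(C)=CCOC(=O)OC(C)(C)C | intermediate
28 | (4S,6R,8R,9S)-8,9-dimethyl-6-(3-methylbut-2-en-1-yl)-6-[(2R)-5-methyl-2-(prop-1-en-2-yl)hex-5-en-1-yl]-4-propyl-3,4,8,9-tetrahydro-2H-pyrano[2,3-f]chromene-2,5,10(6H)-trione | C=C(C)CC[C@H](C[C@@]1(CC=C(C)C)C(=O)C3=C(OC(=O)C[C@@H]3CCC)C2=C1O[C@H](C)[C@H](C)C2=O)C(=C)C | intermediate
29 | CNP0294320.1, (3S)-3-{(2R,3S,8R)-5-hydroxy-2,3-dimethyl-8-(3-methylbut-2-en-1-yl)-8-[(2R)-5-methyl-2-(prop-1-en-2-yl)hex-5-en-1-yl]-4,7-dioxo-3,4,7,8-tetrahydro-2H-chromen-6-yl}hexanoic acid | C=C(C)CC[C@H](C[C@@]1(CC=C(C)C)C(=O)C([C@@H](CCC)CC(=O)O)=C(O)C2=C1O[C@H](C)[C@H](C)C2=O)C(=C)C | target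

**Step count and risks**

Total step count: 16. Longest linear sequence: 11 steps (steps 1–8, 13, 15, 16, from phloroglucinol).

Steps most likely to fail:

1. Step 15 (proposed new method). The prenyl group may stay on oxygen or go to the other ortho carbon (C4a), the ligand may not override the weak facial bias of the substrate, attack may occur at the substituted allyl terminus, or tert-butoxide may epimerise C9. Fallback: set out from 24 and use the known base-mediated alkylative dearomatisation of acylphloroglucinols (LiHMDS, 1.05 equiv, toluene/THF, −78 °C, then prenyl bromide, 0 °C). Because the substrate is a single enantiomer, the two products are diastereomers; 28 is separated by chromatography from its (6S)-epimer F1, and the route is rejoined at 28.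

2. Step 13. Transmetalation at the doubly ortho-substituted aryl–palladium may be slow, so that protodeiodination back to 13 or β-hydride elimination of the alkyl group takes over, and zinc iodide may promote cis-to-trans isomerisation of the chromanone. Fallback: set out from 18 and 14 and replace the organozinc by a radical route. Acid 18 is converted with N-hydroxyphthalimide, N,N′-diisopropylcarbodiimide and cat. DMAP (CH2Cl2) into the N-(acyloxy)phthalimide F2. F2 is then coupled with 14 by nickel-catalysed decarboxylative cross-electrophile coupling (NiBr2(dme), 4,4′-di-tert-butyl-2,2′-bipyridine, Zn, DMA, rt), which is known for aryl iodides and primary redox-active esters. This gives 24 directly and makes step 12 unnecessary.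

3. Step 4. Enantioselectivity may be low for this twisted, electron-rich α-propylstyrene, the palladium hydride may move the alkene into the chain, or the alkenylphenol may dimerise under the acidic conditions. Fallback: set out from 1 and make the stereocentre by reduction instead of carbonylation. Pechmann condensation of 1 with ethyl 3-oxohexanoate (CCCC(=O)CC(=O)OCC; MeSO3H, rt) gives 5,7-dihydroxy-4-propylcoumarin F3. Benzylation of both hydroxyls (BnBr, 2.2 equiv, K2CO3, DMF) gives 5,7-bis(benzyloxy)-4-propylcoumarin F4. The known copper hydride asymmetric conjugate reduction of coumarins (Cu(OAc)2, (R)- or (S)-DTBM-SEGPHOS, (EtO)2MeSiH, t-BuOH, toluene) then gives 9, where the route is rejoined.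

**Further compounds**

F1 | step 15 | (4S,6S,8R,9S)-8,9-dimethyl-6-(3-methylbut-2-en-1-yl)-6-[(2R)-5-methyl-2-(prop-1-en-2-yl)hex-5-en-1-yl]-4-propyl-3,4,8,9-tetrahydro-2H-pyrano[2,3-f]chromene-2,5,10(6H)-trione (C6 epimer of 28) | C=C(C)CC[C@H](C[C@]1(CC=C(C)C)C(=O)C3=C(OC(=O)C[C@@H]3CCC)C2=C1O[C@H](C)[C@H](C)C2=O)C(=C)C
F2 | step 13 | 1,3-dioxoisoindolin-2-yl (3R)-6-methyl-3-(prop-1-en-2-yl)hept-6-enoate | O=C(ON1C(=O)c2ccccc2C1=O)C[C@@H](CCC(C)=C)C(=C)C
F3 | step 4 | 5,7-dihydroxy-4-propyl-2H-chromen-2-one | CCCC1=CC(=O)Oc2cc(O)cc(O)c12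
F4 | step 4 | 5,7-bis(benzyloxy)-4-propyl-2H-chromen-2-one | CCCC1=CC(=O)Oc2cc(OCc3ccccc3)cc(OCc3ccccc3)c12
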